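Numbering (germacrane): C1 furanone C=O, C2=C3 enol ether, C4=C5 ring olefin (C15 on C4), C6/C7 lactone fusion, C8 ester carbon, C9 CH2, C10 quaternary carbon (C14), C11=C13 methylene, C12 lactone C=O.
Cuts: C4=C5 first (intramolecular Horner–Wadsworth–Emmons olefination), then the C8–O ester bond (Mitsunobu, inversion), then C7–C8 (zinc Barbier allylation). This leaves a furanone aldehyde (C1–C4, C8–C10, C14, C15) and a bromomethyl butenolide (C5–C7, C11–C13).
Forward order: the furanone ring is built on one fragment and the lactone ring is bought with the other. The chain is joined at C7–C8, and the nine-membered oxacycle O–C3–C4–C5–C6–C7–C8–C9–C10 is closed last, in the final step, with every sensitive group already in place.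
Enabling feature: C4 sits on C3 of the vinylogous ester O–C3=C2–C1=O of the furanone ring, so a phosphonate at C4 is as acidic as a β-keto phosphonate and LiCl/amine deprotonates it. C5 is the one carbon between C4 and lactone carbon C6 and comes as the CH2OH of the bought butenolide. The planar furanone holds C10–O–C3–C4 antiperiplanar, so the bridged ring can only take up a cis C4=C5 bond and delivers the otherwise disfavoured Z-trisubstituted olefin by itself.
Stereochemistry: C6 is bought in (S)-5-(hydroxymethyl)furan-2(5H)-one, and C7 and C8 are relayed from it in one event (Barbier step). C8 is inverted while the angelate is put on, and C10 comes from (S)-lactic acid by self-regeneration of the stereocentre.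

Key step: step 13

Remark: every compound that carries the phosphonate is taken as a mixture of epimers at C4, a centre that step 13 turns into an sp2 carbon, so it is left undefined in the SMILES.

Step 1
Reactants: 1 (S)-lactic acid
Product: 2 (2S,5S)-2-tert-butyl-5-methyl-1,3-dioxolan-4-one (cis)
Conditions: t-BuCHO, cat. TsOH·H2O, cat. H2SO4, pentane, reflux (Dean–Stark); recrystallisation at −78 °C
Reagents that add atoms: pivalaldehyde CC(C)(C)C=O
Why: Acid-catalysed acetalisation of the α-hydroxy acid under water removal gives mainly the cis-dioxolanone, whose new acetal centre is set by the lactic acid centre under thermodynamic control and stores the chirality for step 2 (self-regeneration of stereocentres).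

Step 2
Reactants: 2 (2S,5S)-2-tert-butyl-5-methyl-1,3-dioxolan-4-one
Product: 3 (2S,5R)-5-allyl-2-tert-butyl-5-methyl-1,3-dioxolan-4-one
Conditions: LDA, THF, −78 °C; allyl bromide, −78 → −30 °C
Reagents that add atoms: allyl bromide C=CCBr
Why: Diastereoselective enolate alkylation, in which the planar lithium enolate is attacked by allyl bromide on the face anti to the tert-butyl group, so that allyl takes the place of the former hydrogen and the quaternary centre C10 is set with the R configuration.

Step 3
Reactants: 4 diethyl (2-oxopropyl)phosphonate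
Product: 5 diethyl (3-oxobutan-2-yl)phosphonate (racemic)
Conditions: NaH, THF, 0 °C; MeI, 0 → 23 °C
Reagents that add atoms: iodomethane CI
Why: C-alkylation of the stabilised sodium salt of a β-keto phosphonate by one equivalent of iodomethane brings in C15, and the new centre at C4 needs no control because step 13 turns it into an sp2 carbon.

Step 4
Reactants: 3 (2S,5R)-5-allyl-2-tert-butyl-5-methyl-1,3-dioxolan-4-one; 5 diethyl (3-oxobutan-2-yl)phosphonate
Product: 7 diethyl {1-[(5R)-5-allyl-5-methyl-4-oxo-4,5-dihydrofuran-2-yl]ethyl}phosphonate, via hydroxy diketone 6 (not isolated)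
Conditions: 5, NaH, THF, 0 °C; n-BuLi, −78 °C; 3, −78 → −40 °C; 2 M HCl, THF, 23 °C
Reagents that add atoms: none
Why: γ-Acylation of a β-keto phosphonate dianion (Claisen-type condensation), in which the more reactive terminal carbanion C2 attacks the activated dioxolanone carbonyl C1 to give a tetrahedral adduct that survives until the acid quench, releases pivalaldehyde only then and leaves an α′-hydroxy 1,3-diketone that undergoes the classical acid-catalysed cyclodehydration to the 3(2H)-furanone without touching C10.

Step 5
Reactants: 7 diethyl {1-[(5R)-5-allyl-5-methyl-4-oxo-4,5-dihydrofuran-2-yl]ethyl}phosphonate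
Product: 8 diethyl {1-[(5R)-5-methyl-4-oxo-5-(2-oxoethyl)-4,5-dihydrofuran-2-yl]ethyl}phosphonate
Conditions: cat. OsO4, NaIO4, 2,6-lutidine, dioxane/H2O, 23 °C
Reagents that add atoms: osmium tetroxide O=[Os](=O)(=O)=O (delivers the oxygen); sodium periodate [Na+].[O-]I(=O)(=O)=O (terminal oxygen source)
Why: Lemieux–Johnson cleavage, in which OsO4 dihydroxylates the isolated monosubstituted alkene far faster than the trisubstituted push–pull C2=C3 bond, periodate cleaves the diol, and the lutidine buffer keeps the β-acyloxy-type aldehyde from eliminating.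

Step 6
Reactants: 9 (S)-5-(hydroxymethyl)furan-2(5H)-one
Product: 10 (S)-5-{[(tert-butyldiphenylsilyl)oxy]methyl}furan-2(5H)-one
Conditions: TBDPSCl, imidazole, CH2Cl2, 0 → 23 °C
Reagents that add atoms: tert-butyldiphenylsilyl chloride CC(C)(C)[Si](Cl)(c1ccccc1)c1ccccc1
Why: Standard silylation of a primary alcohol under imidazole catalysis, mild enough not to enolise the butenolide, so that the bought centre C6 is kept.

Step 7
Reactants: 10 (S)-5-{[(tert-butyldiphenylsilyl)oxy]methyl}furan-2(5H)-one
Product: 12 (S)-5-{[(tert-butyldiphenylsilyl)oxy]methyl}-3-(hydroxymethyl)furan-2(5H)-one, via selenide adduct 11 (not isolated)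
Conditions: PhSeH, n-BuLi, THF, −78 °C; 10; CH2O (monomer in THF), −78 °C; aq NH4Cl; crude 11, 30% H2O2, pyridine, CH2Cl2, 0 °C
Reagents that add atoms: formaldehyde C=O; benzeneselenol [SeH]c1ccccc1 (its selenium stays only in 11)
Why: Selenolate-triggered Michael–aldol sequence (a Morita–Baylis–Hillman surrogate known for butenolides) followed by selenoxide syn-elimination, in which PhSe− adds to C7 anti to the side chain, the enolate takes up formaldehyde at C11 anti to selenium so that H11 ends up syn to selenium, and both temporary centres vanish on elimination towards the carbonyl while C6 is never deprotonated.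

Step 8
Reactants: 12 (S)-5-{[(tert-butyldiphenylsilyl)oxy]methyl}-3-(hydroxymethyl)furan-2(5H)-one
Product: 13 (S)-3-(bromomethyl)-5-{[(tert-butyldiphenylsilyl)oxy]methyl}furan-2(5H)-one
Conditions: CBr4, PPh3, CH2Cl2, 0 °C
Reagents that add atoms: carbon tetrabromide BrC(Br)(Br)Br
Why: Appel bromination converts the primary allylic alcohol into the bromide by SN2 displacement of the oxyphosphonium group under neutral conditions that leave C6 and the silyl ether untouched.

Step 9
Reactants: 13 (S)-3-(bromomethyl)-5-{[(tert-butyldiphenylsilyl)oxy]methyl}furan-2(5H)-one; 8 furanone aldehyde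
Product: 14 (6S,7R,8S,10R)-alcohol: trans-4,5-disubstituted α-methylene-γ-butyrolactone with CH2OTBDPS on C6 and, on C7, the chain CH(OH)–CH2 that ends at C10 of the phosphonate-bearing furanone (C8 epimeric to the target)
Conditions: Zn dust, THF/sat. aq NH4Cl, 0 → 23 °C
Reagents that add atoms: none
Why: Zinc Barbier allylation with allylic transposition, closely precedented for 5-substituted 3-(bromomethyl)butenolides: the allylzinc formed at C13 attacks the aldehyde through C7 on the butenolide face anti to the C5 side chain (C6/C7 trans) by way of a Zimmerman–Traxler chair in which the ring-locked E-type geometry (C6 trans to C13) and an equatorial C9 give the anti C7/C8 pair, hence 7R and 8S, while the C11=C13 methylene lactone is unveiled in the same event.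

Step 10
Reactants: 14 (6S,7R,8S,10R)-alcohol; 15 angelic acid, (Z)-2-methylbut-2-enoic acid
Product: 16 (6S,7R,8R,10R)-angelate (14 with the C8 oxygen inverted and acylated)
Conditions: PPh3, DIAD, toluene, 0 → 23 °C
Reagents that add atoms: none
Why: Mitsunobu esterification, in which the angelate anion displaces the oxyphosphonium group at C8 by SN2 with clean inversion (8S to 8R) under neutral conditions that neither isomerise the Z-configured acid nor touch the methylene lactone, so that correction of C8 and acylation cost one step.

Step 11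
Reactants: 16 (6S,7R,8R,10R)-angelate
Product: 17 primary alcohol (16 with CH2OH on C6)
Conditions: HF·pyridine, pyridine, THF, 0 → 23 °C
Reagents that add atoms: none
Why: Fluoride-mediated cleavage of the silyl ether under buffered acidic conditions avoids the basic alkoxide or fluoride media that would add to the methylene lactone or provoke acyl migration.

Step 12
Reactants: 17 primary alcohol
Product: 18 seco aldehyde (CHO = C5 on C6, phosphonate on C4)
Conditions: Dess–Martin periodinane, CH2Cl2, 0 → 23 °C
Reagents that add atoms: none
Why: Dess–Martin oxidation turns the primary alcohol into the aldehyde under neutral, non-enolising conditions, so that the α-acyloxy centre C6 is not epimerised.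

Step 13
Reactants: 18 seco aldehyde
Product: 19 15-deoxybudlein A
Conditions: LiCl, i-Pr2NEt, MeCN, slow addition of 18 (about 1 mM final), 23 → 45 °C
Reagents that add atoms: none
Why: LiCl/i-Pr2NEt (Masamune–Roush conditions) removes H4, which is acidified by phosphorus and, through C3=C2, by the C1 carbonyl of the furanone ring; the soft lithium-chelated carbanion adds reversibly to the C5 aldehyde, and the β-oxido phosphonate collapses through an oxaphosphetane by syn-elimination of lithium diethyl phosphate, so that the helper group leaves in the ring-closing event itself. The closest known reaction types are intramolecular Horner–Wadsworth–Emmons macrocyclisations under LiCl/amine conditions, olefinations with γ-phosphono-α,β-unsaturated carbonyl compounds, and base-induced vinylogous aldol closures at the γ-carbon of 5-alkyl-3(2H)-furanones. One ring is closed, the nine-membered oxacycle O–C3–C4–C5–C6–C7–C8–C9–C10, in the 9-exo-trig mode (C4 attacks C5, and the C=O bond stays outside the ring). No new stereocentre is formed and the undefined C4 centre is erased; the only stereochemical element created is the C4=C5 geometry, and the bicycle controls it, because C10–O–C3–C4 is held antiperiplanar by the planar furanone, the ring therefore already contains one trans-like unit, and only the adduct that eliminates to the cis (Z) olefin with C3 and C6 on the same side can go on while the others revert. The step needs ring closure over oligomerisation (slow addition at high dilution and a reversible addition step), attack on the aldehyde rather than on the C11=C13 Michael acceptor (conjugate addition of so stabilised an anion is reversible, olefination is not), and retention at C6 (a weak amine base, and a trans lactone that is the more stable epimer).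

Compound list
1 | (S)-lactic acid | C[C@H](O)C(=O)O | starting material
2 | (2S,5S)-2-tert-butyl-5-methyl-1,3-dioxolan-4-one | C[C@@H]1O[C@H](C(C)(C)C)OC1=O | intermediate
3 | (2S,5R)-5-allyl-2-tert-butyl-5-methyl-1,3-dioxolan-4-one | C=CC[C@@]1(C)O[C@H](C(C)(C)C)OC1=O | intermediate
4 | diethyl (2-oxopropyl)phosphonate | CC(=O)CP(=O)(OCC)OCC | starting material
5 | diethyl (3-oxobutan-2-yl)phosphonate (racemic) | CC(=O)C(C)P(=O)(OCC)OCC | intermediate
6 | diethyl [(6R)-6-hydroxy-6-methyl-3,5-dioxonon-8-en-2-yl]phosphonate (not isolated) | C=CC[C@@](C)(O)C(=O)CC(=O)C(C)P(=O)(OCC)OCC | intermediate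
7 | diethyl {1-[(5R)-5-allyl-5-methyl-4-oxo-4,5-dihydrofuran-2-yl]ethyl}phosphonate | C=CC[C@@]1(C)OC(=CC1=O)C(C)P(=O)(OCC)OCC | intermediate
8 | diethyl {1-[(5R)-5-methyl-4-oxo-5-(2-oxoethyl)-4,5-dihydrofuran-2-yl]ethyl}phosphonate | O=CC[C@@]1(C)OC(=CC1=O)C(C)P(=O)(OCC)OCC | intermediate
9 | (S)-5-(hydroxymethyl)furan-2(5H)-one | O=C1O[C@H](CO)C=C1 | starting material
10 | (S)-5-{[(tert-butyldiphenylsilyl)oxy]methyl}furan-2(5H)-one | O=C1O[C@H](CO[Si](c2ccccc2)(c2ccccc2)C(C)(C)C)C=C1 | intermediate
11 | 3,4-trans-4,5-trans-5-{[(tert-butyldiphenylsilyl)oxy]methyl}-3-(hydroxymethyl)-4-(phenylselanyl)dihydrofuran-2(3H)-one (not isolated) | O=C1O[C@H](CO[Si](c2ccccc2)(c2ccccc2)C(C)(C)C)[C@@H]([Se]c2ccccc2)[C@@H]1CO | intermediate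
12 | (S)-5-{[(tert-butyldiphenylsilyl)oxy]methyl}-3-(hydroxymethyl)furan-2(5H)-one | O=C1O[C@H](CO[Si](c2ccccc2)(c2ccccc2)C(C)(C)C)C=C1CO | intermediate
13 | (S)-3-(bromomethyl)-5-{[(tert-butyldiphenylsilyl)oxy]methyl}furan-2(5H)-one | O=C1O[C@H](CO[Si](c2ccccc2)(c2ccccc2)C(C)(C)C)C=C1CBr | intermediate
14 | (6S,7R,8S,10R)-Barbier alcohol | C=C1C(=O)O[C@H](CO[Si](c2ccccc2)(c2ccccc2)C(C)(C)C)[C@H]1[C@@H](O)C[C@@]2(C)OC(=CC2=O)C(C)P(=O)(OCC)OCC | intermediate
15 | angelic acid | C/C=C(/C)C(=O)O | starting material
16 | (6S,7R,8R,10R)-angelate silyl ether | C=C1C(=O)O[C@H](CO[Si](c2ccccc2)(c2ccccc2)C(C)(C)C)[C@H]1[C@H](OC(=O)/C(C)=C\C)C[C@@]2(C)OC(=CC2=O)C(C)P(=O)(OCC)OCC | intermediate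
17 | (6S,7R,8R,10R)-primary alcohol | C=C1C(=O)O[C@H](CO)[C@H]1[C@H](OC(=O)/C(C)=C\C)C[C@@]2(C)OC(=CC2=O)C(C)P(=O)(OCC)OCC | intermediate
18 | (6S,7R,8R,10R)-seco aldehyde phosphonate | C=C1C(=O)O[C@H](C=O)[C@H]1[C@H](OC(=O)/C(C)=C\C)C[C@@]2(C)OC(=CC2=O)C(C)P(=O)(OCC)OCC | intermediate
19 | 15-deoxybudlein A (6R,7R,8R,10R; 4Z) | C=C1C(=O)O[C@@H]2/C=C(/C)C3=CC(=O)[C@@](C)(C[C@@H](OC(=O)/C(C)=C\C)[C@@H]12)O3 | target

Total step count: 13. Longest linear sequence: 9 steps (1, 2, 4, 5, 9, 10, 11, 12, 13).

Steps most likely to fail
1. Step 13: the strained ring may close too slowly, so that oligomerisation, epimerisation at C6 or conjugate addition to the methylene lactone take over. The fallback replaces carbonyl olefination by ring-closing metathesis; it sets out from 16 and comes back at 19. The phosphonate of 16 is spent in an intermolecular Horner–Wadsworth–Emmons reaction with aqueous formaldehyde (K2CO3, THF) to give the isopropenyl furanone F1. HF·pyridine then gives the primary alcohol F2, Dess–Martin periodinane the aldehyde F3, and Ph3P=CH2 at −78 °C the vinyl lactone F4. Second-generation Hoveyda–Grubbs catalyst in hot dilute toluene closes C4=C5 with loss of ethene and gives 19.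
2. Step 10: substitution at the hindered C8 may lose to elimination towards the acidic H7, or the phosphine may isomerise the Z acid. The fallback sets 8R directly through an open transition state and then acylates with retention; it sets out from 13 (and 8) and comes back at 16. Stannylation of 13 with hexabutylditin and cat. Pd2(dba)3 gives the allylstannane F5. BF3·OEt2 at −78 °C adds F5 to 8 through an open antiperiplanar transition state, which gives the syn C7/C8 pair whatever the geometry of the allyl unit, and yields the 8R alcohol F6. Yamaguchi esterification of F6 with 15 (2,4,6-trichlorobenzoyl chloride, Et3N, then DMAP, toluene) gives 16.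
3. Step 4: attack at the hindered carbonyl may be slow, and proton transfer or early release of pivalaldehyde, followed by its olefination, may consume the dianion. The fallback builds the furanone from an ynone and puts phosphorus on afterwards; it sets out from 3 and comes back at 7. 1-Butynyllithium adds to 3 to give, after work-up, the hydroxy ynone F7. Ph3PAuCl/AgOTf cyclises F7 (5-endo-dig) to the 5-ethylfuranone F8. NBS/AIBN brominates C4 to give the bromide F9, and a Michaelis–Arbuzov reaction with P(OEt)3 gives 7.

Further compounds
F1 | step 13 | isopropenyl furanone (16 with C(CH3)=CH2 on C3) | C=C1C(=O)O[C@H](CO[Si](c2ccccc2)(c2ccccc2)C(C)(C)C)[C@H]1[C@H](OC(=O)/C(C)=C\C)C[C@@]2(C)OC(=CC2=O)C(C)=C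
F2 | step 13 | primary alcohol of the isopropenyl series | C=C1C(=O)O[C@H](CO)[C@H]1[C@H](OC(=O)/C(C)=C\C)C[C@@]2(C)OC(=CC2=O)C(C)=C
F3 | step 13 | aldehyde of the isopropenyl series | C=C1C(=O)O[C@H](C=O)[C@H]1[C@H](OC(=O)/C(C)=C\C)C[C@@]2(C)OC(=CC2=O)C(C)=C
F4 | step 13 | vinyl lactone (metathesis diene) | C=C1C(=O)O[C@H](C=C)[C@H]1[C@H](OC(=O)/C(C)=C\C)C[C@@]2(C)OC(=CC2=O)C(C)=C
F5 | step 10 | (S)-5-{[(tert-butyldiphenylsilyl)oxy]methyl}-3-[(tributylstannyl)methyl]furan-2(5H)-one | O=C1O[C@H](CO[Si](c2ccccc2)(c2ccccc2)C(C)(C)C)C=C1C[Sn](CCCC)(CCCC)CCCC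
F6 | step 10 | (6S,7R,8R,10R)-alcohol (C8 epimer of 14) | C=C1C(=O)O[C@H](CO[Si](c2ccccc2)(c2ccccc2)C(C)(C)C)[C@H]1[C@H](O)C[C@@]2(C)OC(=CC2=O)C(C)P(=O)(OCC)OCC
F7 | step 4 | (R)-4-hydroxy-4-methylnon-1-en-6-yn-5-one | C=CC[C@@](C)(O)C(=O)C#CCC
F8 | step 4 | (R)-2-allyl-5-ethyl-2-methylfuran-3(2H)-one | C=CC[C@@]1(C)OC(=CC1=O)CC
F9 | step 4 | (2R)-2-allyl-5-(1-bromoethyl)-2-methylfuran-3(2H)-one | C=CC[C@@]1(C)OC(=CC1=O)C(C)Br
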